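**Retrosynthetic overview**

1. Endgame: the target comes from its ethyl α-keto ester. The tetronic acid and the 19-membered carbocycle come from a transannular Lacey–Dieckmann contraction of a 21-membered β-keto macrolactone, which comes from an intramolecular Stille coupling at the central bond of the E,E-diene. Its seco ester comes from a Roskamp coupling of a western tertiary diazoacetate with an eastern thiolane aldehyde.
2. Western cyclohexene: cut into two three-carbon halves. The CH2–C(spiro) bond and the ring C=C are made in one operation from a dioxolanone-masked α-hydroxy acid carrying a CH2PPh3+ group (enolate/ylide pair) and an α-methylene methyl ketone with an allylic acetate. The exocyclic methylene left behind is then hydrogenated to the ring CH(CH3).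
3. Enabling feature: number the cyclohexene C1 (spiro carbon, also C5 of the tetronate ring), C2 (CH with side chain), C3 (CH=), C4 (C(CH3)=), C5 (CH(CH3)), C6 (CH2). C1 is an α-oxy-α-acyl carbon, i.e. an enolisable α-hydroxy-acid centre, and C3 lies 1,3 to it, so C1/C3 can be enolate and ylide carbons. C6–C5–C4 is the skeleton of a 2-substituted allyl methyl ketone, electrophilic at C6 and C4.
4. Eastern part: the thiolane comes from C–S ring closure after an amine-catalysed Michael addition of a β-acetylthio aldehyde to a 2-oxo-3-enoate. The side chain comes from oxazolidinone-directed alkylation (methyl centre), cross-metathesis, alkyne hydrozirconation and (R)-epichlorohydrin (carbinol centre).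
5. Ring order: γ-butyrolactone (temporary) → 1,3-dioxolan-4-one (temporary) → cyclohexene → thiolane → 21-membered macrolactone → tetronic acid (with contraction to the 19-membered carbocycle).

Key step: step 9

Remark 1: steps 1–15 give the western fragment, steps 16–27 the eastern fragment, steps 28–31 join and finish them. The facial sense of the two catalyst-controlled steps (1 and 26) is assumed by analogy with the accepted models for BINAP–rhodium additions to cyclic enoates and for diarylprolinol silyl ether enamines.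
Remark 2: the keto aldehydes of steps 26 and 27 are drawn open-chain although they should sit largely as cyclic hemiacetals, and the lactol of step 12 is an anomeric mixture.

Step 1
Reactants: 1 furan-2(5H)-one; 2 potassium trifluoro(vinyl)borate
Product: 3 (4R)-4-ethenyloxolan-2-one
Conditions: [Rh(cod)2]BF4 (3 mol %), (R)-BINAP, toluene/H2O, 100 °C
Reagents that add atoms: none
Why: Rhodium-catalysed asymmetric conjugate addition of an alkenylboron reagent to a butenolide; the (R)-BINAP ligand selects the enoate face and should set the ring CH (later the side-chain-bearing CH of the cyclohexene) as R.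

Step 2
Reactants: 3
Product: 5 (4S)-4-(2-hydroxyethyl)oxolan-2-one, via alkylborane 4 (not isolated)
Conditions: 9-BBN, THF, 0 °C to rt; then NaBO3·4H2O, H2O, rt
Reagents that add atoms: sodium perborate, O=BO[O-].[Na+]
Why: Anti-Markovnikov hydroboration–oxidation of the monosubstituted alkene; 9-BBN leaves the lactone alone and the stereocentre is not involved (its descriptor changes only by priority).

Step 3
Reactants: 5
Product: 6 2-[(3S)-5-oxooxolan-3-yl]ethyl 2,2-dimethylpropanoate
Conditions: t-BuCOCl, pyridine, DMAP (cat.), CH2Cl2, 0 °C to rt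
Reagents that add atoms: pivaloyl chloride, CC(C)(C)C(Cl)=O
Why: O-Acylation; the pivalate is chosen because it has no α-hydrogen and so survives the strong bases of steps 4 and 9.

Step 4
Reactants: 6
Product: 7 2-[(3R,4S)-4-hydroxy-5-oxooxolan-3-yl]ethyl 2,2-dimethylpropanoate
Conditions: LiN(SiMe3)2, THF, −78 °C; then 3-phenyl-2-(phenylsulfonyl)oxaziridine, −78 °C; NH4Cl
Reagents that add atoms: 3-phenyl-2-(phenylsulfonyl)oxaziridine, O=S(=O)(c1ccccc1)N1OC1c1ccccc1
Why: Electrophilic hydroxylation of the lactone enolate by an N-sulfonyloxaziridine; the reagent should approach anti to the adjacent side chain, giving the trans hydroxy lactone and the (S) carbinol centre that steers the acetal in step 6.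

Step 5
Reactants: 7
Product: 8 [(2S,3S)-3-carboxy-3-hydroxy-2-{2-[(2,2-dimethylpropanoyl)oxy]ethyl}propyl]triphenylphosphonium bromide
Conditions: Ph3P·HBr, sulfolane, 120 °C
Reagents that add atoms: triphenylphosphine hydrobromide, [Br-].c1ccc(cc1)[PH+](c1ccccc1)c1ccccc1
Why: Acid-promoted O-alkyl cleavage of the γ-lactone by bromide followed by SN2 displacement with triphenylphosphine, the known route from lactones to (ω-carboxyalkyl)phosphonium salts; no stereocentre is touched and the phosphonium group cannot re-lactonise.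

Step 6
Reactants: 8
Product: 9 {(2S)-2-[(2S,4S)-2-tert-butyl-5-oxo-1,3-dioxolan-4-yl]-4-[(2,2-dimethylpropanoyl)oxy]butyl}triphenylphosphonium bromide
Conditions: t-BuCHO, p-TsOH·H2O (10 mol %), CH2Cl2, reflux over 4 Å molecular sieves
Reagents that add atoms: pivalaldehyde, CC(C)(C)C=O
Why: Acid-catalysed acetalisation of the α-hydroxy acid under equilibrating conditions should give the cis-2,5-disubstituted dioxolanone, so the new acetal centre (S) is set by the carbinol centre and stores its configuration for step 9.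

Step 7
Reactants: 10 but-3-en-2-one
Product: 11 3-(hydroxymethyl)but-3-en-2-one
Conditions: aqueous CH2O, DABCO (10 mol %), THF/H2O, rt
Reagents that add atoms: formaldehyde, C=O
Why: Morita–Baylis–Hillman reaction of the enone with formaldehyde under tertiary-amine catalysis.

Step 8
Reactants: 11
Product: 12 2-methylidene-3-oxobutyl acetate
Conditions: Ac2O, pyridine, DMAP (cat.), CH2Cl2, 0 °C
Reagents that add atoms: acetic anhydride, CC(=O)OC(C)=O
Why: Acetylation installs the allylic leaving group needed for conjugate addition–elimination.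

Step 9
Reactants: 9; 12
Product: 15 2-[(2S,5S,6R)-2-tert-butyl-8-methyl-9-methylidene-4-oxo-1,3-dioxaspiro[4.5]dec-7-en-6-yl]ethyl 2,2-dimethylpropanoate, via ylide enolate 13 (not isolated), via keto ylide 14 (not isolated)
Conditions: KN(SiMe3)2 (2.1 equiv), THF, −78 °C; then 12, −78 °C to rt
Reagents that add atoms: none
Why: Proposed new method: two equivalents of base convert 9 into the ylide–enolate 13, and, as the last-formed and more basic carbanion, the dioxolanone enolate carbon should add to the CH2= terminus of 12 and expel acetate (conjugate addition–elimination, the known allylation of such acetal-lactone enolates), which makes the CH2–C(spiro) bond and unveils the methyl ketone of 14 without any proton transfer; the untouched ylide then closes the ring by an intramolecular Wittig reaction (6-exo-trig attack of the ylide carbon on C=O, then loss of Ph3P=O), which makes the ring CH=C(CH3) bond with its geometry fixed by the ring. The closest known reaction types are the [3+3] Michael–Wittig cyclohexene annulations of bifunctional phosphoranes with enones and the alkylation of 2-tert-butyl-1,3-dioxolan-4-one enolates; what is new is a non-stabilised ylide standing by as a spectator during the enolate C–C bond formation. The only new stereocentre, the spiro carbon, is controlled by the acetal tert-butyl group: the electrophile enters the enolate face anti to it, i.e. with retention of the original configuration (self-regeneration of the stereocentre). The step needs site selectivity (the enolate and not the ylide attacks 12; the ylide attacks the ketone and not the acetate or pivalate); this should be secured by the higher nucleophilicity of the enolate at −78 °C, by the low reactivity of non-stabilised ylides toward esters and enone C=C at that temperature, and by the tether that makes the Wittig closure intramolecular.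

Step 10
Reactants: 15
Product: 16 2-[(2S,5S,6R,9R)-2-tert-butyl-8,9-dimethyl-4-oxo-1,3-dioxaspiro[4.5]dec-7-en-6-yl]ethyl 2,2-dimethylpropanoate
Conditions: H2 (1 atm), RhCl(PPh3)3 (10 mol %), benzene, rt
Reagents that add atoms: none
Why: Homogeneous hydrogenation that should reduce only the 1,1-disubstituted exocyclic alkene of the diene; hydrogen is expected to arrive anti to the axial C–O bond of the spiro carbon (side chain pseudoequatorial), which sets the ring CH(CH3) centre as R with methyl cis to oxygen, the usual kinetic axial-methyl outcome for methylenecyclohexanes.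

Step 11
Reactants: 16
Product: 17 methyl (1S,2R,5R)-1-hydroxy-2-(2-hydroxyethyl)-4,5-dimethylcyclohex-3-ene-1-carboxylate
Conditions: NaOMe (0.5 equiv), MeOH, 0 to 50 °C
Reagents that add atoms: methanol, CO
Why: Methoxide-catalysed transesterification opens the activated dioxolanone to the tertiary α-hydroxy methyl ester (releasing pivalaldehyde) and removes the pivalate; no stereocentre is epimerisable.

Step 12
Reactants: 17
Product: 18 methyl (3aR,6R,7aS)-2-hydroxy-5,6-dimethyl-2,3,3a,6,7,7a-hexahydro-1-benzofuran-7a-carboxylate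
Conditions: Dess–Martin periodinane (1.1 equiv), NaHCO3, CH2Cl2, 0 °C
Reagents that add atoms: none
Why: Dess–Martin oxidation of the primary alcohol (the tertiary one is inert) gives the aldehyde, which should close onto the tertiary hydroxyl as a five-membered lactol.

Step 13
Reactants: 18
Product: 19 methyl (1S,2R,5R)-1-hydroxy-4,5-dimethyl-2-(prop-2-yn-1-yl)cyclohex-3-ene-1-carboxylate
Conditions: dimethyl (1-diazo-2-oxopropyl)phosphonate, K2CO3, MeOH, rt
Reagents that add atoms: dimethyl (1-diazo-2-oxopropyl)phosphonate, COP(=O)(OC)C(=[N+]=[N-])C(C)=O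
Why: Ohira–Bestmann alkynylation (Seyferth–Gilbert homologation) works on lactols through the open hydroxy aldehyde and gives the terminal alkyne.

Step 14
Reactants: 19
Product: 20 methyl (1S,2R,5R)-1-hydroxy-4,5-dimethyl-2-[(2E)-3-(tributylstannyl)prop-2-en-1-yl]cyclohex-3-ene-1-carboxylate
Conditions: Bu3SnH, Pd2(dba)3 (1 mol %), Cy3P·HBF4, i-Pr2NEt, CH2Cl2, 0 °C
Reagents that add atoms: tributylstannane, CCCC[SnH](CCCC)CCCC
Why: Palladium-catalysed syn-hydrostannation with a bulky trialkylphosphine should place tin on the terminal carbon and give the (E)-alkenylstannane.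

Step 15
Reactants: 20
Product: 22 methyl (1S,2R,5R)-1-[(diazoacetyl)oxy]-4,5-dimethyl-2-[(2E)-3-(tributylstannyl)prop-2-en-1-yl]cyclohex-3-ene-1-carboxylate, via tosylhydrazone ester 21 (not isolated)
Conditions: TsNHN=CHCOCl, PhNMe2, CH2Cl2, 0 °C; then Et3N, 0 °C to rt
Reagents that add atoms: glyoxylic acid chloride p-toluenesulfonylhydrazone, Cc1ccc(cc1)S(=O)(=O)N/N=C/C(Cl)=O
Why: Acylation of the tertiary alcohol by the acid chloride and base-induced loss of sulfinate from the tosylhydrazone (Bamford–Stevens-type elimination) is an established one-flask route to diazoacetates.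

Step 16
Reactants: 23 (2R)-2-(chloromethyl)oxirane
Product: 24 (2R)-1-chloropent-4-en-2-ol
Conditions: CH2=CHMgBr, CuI (10 mol %), THF, −40 °C
Reagents that add atoms: vinylmagnesium bromide, C=C[Mg]Br
Why: Copper-catalysed Grignard opening of the epoxide at its CH2 terminus; the stereocentre is not touched.

Step 17
Reactants: 24
Product: 26 (4R)-hept-6-en-1-yn-4-ol, via epoxide 25 (not isolated)
Conditions: LiC≡CH·H2NCH2CH2NH2 (2.5 equiv), DMSO, 0 °C to rt
Reagents that add atoms: lithium acetylide (ethylenediamine complex), [Li+].[C-]#C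
Why: The acetylide first closes the chlorohydrin to the terminal epoxide and then opens it at CH2 (SN2), so the carbinol centre keeps its configuration.

Step 18
Reactants: 26
Product: 27 tert-butyl{[(4R)-hept-6-en-1-yn-4-yl]oxy}dimethylsilane
Conditions: t-BuMe2SiCl, imidazole, DMF, rt
Reagents that add atoms: tert-butyl(chloro)dimethylsilane, CC(C)(C)[Si](C)(C)Cl
Why: Silyl protection of the secondary alcohol.

Step 19
Reactants: 27
Product: 29 tert-butyl{[(1E,4R)-1-iodohepta-1,6-dien-4-yl]oxy}dimethylsilane, via alkenylzirconocene 28 (not isolated)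
Conditions: Cp2Zr(H)Cl (1.1 equiv), CH2Cl2, 0 °C to rt; then I2, 0 °C
Reagents that add atoms: iodine, II
Why: Hydrozirconation adds Zr–H syn and anti-Markovnikov to the terminal alkyne faster than to the terminal alkene, and iodinolysis with retention gives the (E)-iodoalkene.

Step 20
Reactants: 29
Product: 30 (2E,5R,7E)-5-[(tert-butyldimethylsilyl)oxy]-8-iodoocta-2,7-dienal
Conditions: (E)-but-2-enal (5 equiv), second-generation Hoveyda–Grubbs catalyst (5 mol %), CH2Cl2, 40 °C
Reagents that add atoms: (E)-but-2-enal, C/C=C/C=O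
Why: Cross-metathesis of a terminal alkene with an electron-poor enal partner should give the (E)-enal; the 1,2-disubstituted iodoalkene is a poor metathesis substrate.

Step 21
Reactants: 30
Product: 31 (2E,5R,7E)-5-[(tert-butyldimethylsilyl)oxy]-8-iodoocta-2,7-dien-1-ol
Conditions: NaBH4, CeCl3·7H2O, MeOH, −40 °C
Reagents that add atoms: none
Why: Luche 1,2-reduction of the enal.

Step 22
Reactants: 31
Product: 32 {[(1E,4R,6E)-8-bromo-1-iodoocta-1,6-dien-4-yl]oxy}(tert-butyl)dimethylsilane
Conditions: CBr4, PPh3, CH2Cl2, 0 °C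
Reagents that add atoms: tetrabromomethane, BrC(Br)(Br)Br
Why: Appel bromination of the primary allylic alcohol, which should proceed without allylic transposition in the cold.

Step 23
Reactants: 32; 33 (4R)-4-benzyl-3-propanoyl-1,3-oxazolidin-2-one
Product: 34 (4R)-4-benzyl-3-[(2S,4E,7R,9E)-7-[(tert-butyldimethylsilyl)oxy]-10-iodo-2-methyldeca-4,9-dienoyl]-1,3-oxazolidin-2-one
Conditions: NaN(SiMe3)2, THF, −78 °C; then 32, −78 to −40 °C
Reagents that add atoms: none
Why: Alkylation of the chelated (Z)-sodium enolate of the N-propanoyl oxazolidinone by the allylic bromide on the face opposite the benzyl group should set the methyl-bearing stereocentre as S.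

Step 24
Reactants: 34
Product: 35 (2S,4E,7R,9E)-7-[(tert-butyldimethylsilyl)oxy]-10-iodo-2-methyldeca-4,9-dien-1-ol
Conditions: LiBH4, MeOH (1.1 equiv), Et2O, 0 °C
Reagents that add atoms: none
Why: Reductive cleavage of the N-acyl oxazolidinone returns the auxiliary and gives the primary alcohol without touching the stereocentre.

Step 25
Reactants: 35; 36 ethyl 2-oxo-3-(triphenyl-λ5-phosphanylidene)propanoate
Product: 38 ethyl (3E,5S,7E,10R,12E)-10-[(tert-butyldimethylsilyl)oxy]-13-iodo-5-methyl-2-oxotrideca-3,7,12-trienoate, via aldehyde 37 (not isolated)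
Conditions: Dess–Martin periodinane, NaHCO3, CH2Cl2, 0 °C; then 36, rt
Reagents that add atoms: none
Why: Dess–Martin oxidation followed in the same flask by a Wittig reaction with the stabilised acyl ylide should give the (E)-2-oxo-3-enoate; the buffered, base-free conditions protect the α-stereocentre of the aldehyde.

Step 26
Reactants: 38; 39 prop-2-enal; 40 ethanethioic S-acid
Product: 42 ethyl (4S,5S,7E,10R,12E)-4-[(2S)-1-(acetylsulfanyl)-3-oxopropan-2-yl]-10-[(tert-butyldimethylsilyl)oxy]-13-iodo-5-methyl-2-oxotrideca-7,12-dienoate, via thioester aldehyde 41 (not isolated)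
Conditions: 40, 39, CH2Cl2, 0 °C; then 38, (R)-2-[diphenyl(trimethylsilyloxy)methyl]pyrrolidine (20 mol %), PhCO2H (20 mol %), 0 °C to rt
Reagents that add atoms: none
Why: Sulfa-Michael addition of the thioacid to acrolein, then amine-catalysed Michael addition of the resulting aldehyde (as its enamine) to the 2-oxo-3-enoate; the catalyst shields one enamine face and the synclinal transition state should set the carbon that becomes thiolane C3 as S, while the aldehyde α-centre is provisional.

Step 27
Reactants: 42
Product: 44 ethyl {(2S,3S,4R)-4-formyl-3-[(2S,4E,7R,9E)-7-[(tert-butyldimethylsilyl)oxy]-10-iododeca-4,9-dien-2-yl]thiolan-2-yl}(oxo)acetate, via bromo ketone 43 (not isolated)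
Conditions: NBS (1.0 equiv), THF/H2O, −20 °C; then K2CO3, EtOH, 0 °C to rt
Reagents that add atoms: none
Why: Bromination of the enolised α-keto ester, ethanolysis of the thioacetate and 5-exo-tet S-alkylation close the thiolane; under the carbonate the two α-carbonyl ring centres (C2 and C4) should equilibrate to the all-trans arrangement relative to the fixed C3 centre.

Step 28
Reactants: 22; 44
Product: 45 β-keto ester in which the tertiary oxygen of 22 carries the 3-oxopropanoyl group bound to thiolane C4 of 44 (all configurations as in 22 and 44)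
Conditions: SnCl2 (10 mol %), CH2Cl2, rt
Reagents that add atoms: none
Why: Roskamp reaction: SnCl2-catalysed addition of the diazoacetate to the aldehyde with hydride shift and loss of N2 gives the β-keto ester; the α-keto ester should react far more slowly.

Step 29
Reactants: 45
Product: 46 21-membered macrolactone with the (E,E)-diene closed (all stereocentres as in 45)
Conditions: Pd2(dba)3 (10 mol %), AsPh3, DMF, 45 °C, 0.001 M
Reagents that add atoms: none
Why: Intramolecular Stille coupling under high dilution (oxidative addition of zerovalent palladium to the iodoalkene, transmetalation, reductive elimination) forms the central diene bond with retention of both alkene geometries.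

Step 30
Reactants: 46
Product: 47 ethyl ester of the target (3-acyl tetronic acid and free secondary alcohol)
Conditions: Bu4NF (3 equiv), THF, 0 °C to rt; then dilute HCl
Reagents that add atoms: none
Why: Fluoride acts as base for the Lacey–Dieckmann cyclisation (β-keto ester enolate onto the neighbouring methyl ester, 5-exo-trig), which forms the 3-acyl tetronic acid and contracts the macrocycle to the 19-membered carbocycle, and the same reagent cleaves the silyl ether.

Step 31
Reactants: 47
Product: 48 target CNP0224658.3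
Conditions: LiOH (3 equiv), THF/H2O, 0 °C; then 1 M HCl
Reagents that add atoms: lithium hydroxide, [Li+].[OH-]
Why: Saponification of the activated α-keto ethyl ester; the tetronic acid survives as its anion and the thiolane centres are already in their thermodynamic all-trans arrangement.

**Compound list**

1 | furan-2(5H)-one | O=C1C=CCO1 | starting material
2 | potassium trifluoro(vinyl)borate | C=C[B-](F)(F)F.[K+] | starting material
3 | (4R)-4-ethenyloxolan-2-one | O=C1C[C@H](C=C)CO1 | intermediate
4 | (4S)-4-[2-(9-borabicyclo[3.3.1]nonan-9-yl)ethyl]oxolan-2-one | O=C1C[C@H](CCB2C3CCCC2CCC3)CO1 | intermediate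
5 | (4S)-4-(2-hydroxyethyl)oxolan-2-one | O=C1C[C@H](CCO)CO1 | intermediate
6 | 2-[(3S)-5-oxooxolan-3-yl]ethyl 2,2-dimethylpropanoate | O=C1C[C@H](CCOC(=O)C(C)(C)C)CO1 | intermediate
7 | 2-[(3R,4S)-4-hydroxy-5-oxooxolan-3-yl]ethyl 2,2-dimethylpropanoate (hydroxyl trans to side chain) | O=C1[C@@H](O)[C@H](CCOC(=O)C(C)(C)C)CO1 | intermediate
8 | [(2S,3S)-3-carboxy-3-hydroxy-2-{2-[(2,2-dimethylpropanoyl)oxy]ethyl}propyl]triphenylphosphonium bromide | OC(=O)[C@@H](O)[C@@H](C[P+](c1ccccc1)(c1ccccc1)c1ccccc1)CCOC(=O)C(C)(C)C.[Br-] | intermediate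
9 | {(2S)-2-[(2S,4S)-2-tert-butyl-5-oxo-1,3-dioxolan-4-yl]-4-[(2,2-dimethylpropanoyl)oxy]butyl}triphenylphosphonium bromide (cis acetal) | CC(C)(C)[C@H]1O[C@@H]([C@@H](C[P+](c2ccccc2)(c2ccccc2)c2ccccc2)CCOC(=O)C(C)(C)C)C(=O)O1.[Br-] | intermediate
10 | but-3-en-2-one | CC(=O)C=C | starting material
11 | 3-(hydroxymethyl)but-3-en-2-one | CC(=O)C(=C)CO | intermediate
12 | 2-methylidene-3-oxobutyl acetate | CC(=O)OCC(=C)C(C)=O | intermediate
13 | potassium enolate of the dioxolanone of 9 with the phosphonium converted into its ylide | CC(C)(C)[C@H]1OC(=C([O-])O1)[C@@H](C=P(c1ccccc1)(c1ccccc1)c1ccccc1)CCOC(=O)C(C)(C)C.[K+] | intermediate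
14 | C-allylated keto ylide (new CH2 trans to tert-butyl) | CC(C)(C)[C@H]1O[C@@](CC(=C)C(C)=O)([C@@H](C=P(c2ccccc2)(c2ccccc2)c2ccccc2)CCOC(=O)C(C)(C)C)C(=O)O1 | intermediate
15 | 2-[(2S,5S,6R)-2-tert-butyl-8-methyl-9-methylidene-4-oxo-1,3-dioxaspiro[4.5]dec-7-en-6-yl]ethyl 2,2-dimethylpropanoate | CC(C)(C)[C@H]1O[C@]2(CC(=C)C(C)=C[C@H]2CCOC(=O)C(C)(C)C)C(=O)O1 | intermediate
16 | 2-[(2S,5S,6R,9R)-2-tert-butyl-8,9-dimethyl-4-oxo-1,3-dioxaspiro[4.5]dec-7-en-6-yl]ethyl 2,2-dimethylpropanoate | CC(C)(C)[C@H]1O[C@]2(C[C@@H](C)C(C)=C[C@H]2CCOC(=O)C(C)(C)C)C(=O)O1 | intermediate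
17 | methyl (1S,2R,5R)-1-hydroxy-2-(2-hydroxyethyl)-4,5-dimethylcyclohex-3-ene-1-carboxylate | COC(=O)[C@]1(O)C[C@@H](C)C(C)=C[C@H]1CCO | intermediate
18 | methyl (3aR,6R,7aS)-2-hydroxy-5,6-dimethyl-2,3,3a,6,7,7a-hexahydro-1-benzofuran-7a-carboxylate (lactol, both anomers) | COC(=O)[C@]12C[C@@H](C)C(C)=C[C@H]1CC(O)O2 | intermediate
19 | methyl (1S,2R,5R)-1-hydroxy-4,5-dimethyl-2-(prop-2-yn-1-yl)cyclohex-3-ene-1-carboxylate | COC(=O)[C@]1(O)C[C@@H](C)C(C)=C[C@H]1CC#C | intermediate
20 | methyl (1S,2R,5R)-1-hydroxy-4,5-dimethyl-2-[(2E)-3-(tributylstannyl)prop-2-en-1-yl]cyclohex-3-ene-1-carboxylate | COC(=O)[C@]1(O)C[C@@H](C)C(C)=C[C@H]1C/C=C/[Sn](CCCC)(CCCC)CCCC | intermediate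
21 | glyoxylate tosylhydrazone ester of 20 | COC(=O)[C@]1(OC(=O)/C=N/NS(=O)(=O)c2ccc(C)cc2)C[C@@H](C)C(C)=C[C@H]1C/C=C/[Sn](CCCC)(CCCC)CCCC | intermediate
22 | methyl (1S,2R,5R)-1-[(diazoacetyl)oxy]-4,5-dimethyl-2-[(2E)-3-(tributylstannyl)prop-2-en-1-yl]cyclohex-3-ene-1-carboxylate | COC(=O)[C@]1(OC(=O)C=[N+]=[N-])C[C@@H](C)C(C)=C[C@H]1C/C=C/[Sn](CCCC)(CCCC)CCCC | intermediate
23 | (2R)-2-(chloromethyl)oxirane | ClC[C@H]1CO1 | starting material
24 | (2R)-1-chloropent-4-en-2-ol | ClC[C@H](O)CC=C | intermediate
25 | (2R)-2-(prop-2-en-1-yl)oxirane | C=CC[C@@H]1CO1 | intermediate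
26 | (4R)-hept-6-en-1-yn-4-ol | C#CC[C@H](O)CC=C | intermediate
27 | tert-butyl{[(4R)-hept-6-en-1-yn-4-yl]oxy}dimethylsilane | C#CC[C@H](O[Si](C)(C)C(C)(C)C)CC=C | intermediate
28 | (E)-alkenyl(chloro)zirconocene from 27 | CC(C)(C)[Si](C)(C)O[C@@H](C/C=C/[Zr](Cl)(C1C=CC=C1)C1C=CC=C1)CC=C | intermediate
29 | tert-butyl{[(1E,4R)-1-iodohepta-1,6-dien-4-yl]oxy}dimethylsilane | I/C=C/C[C@H](O[Si](C)(C)C(C)(C)C)CC=C | intermediate
30 | (2E,5R,7E)-5-[(tert-butyldimethylsilyl)oxy]-8-iodoocta-2,7-dienal | O=C/C=C/C[C@@H](O[Si](C)(C)C(C)(C)C)C/C=C/I | intermediate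
31 | (2E,5R,7E)-5-[(tert-butyldimethylsilyl)oxy]-8-iodoocta-2,7-dien-1-ol | OC/C=C/C[C@@H](O[Si](C)(C)C(C)(C)C)C/C=C/I | intermediate
32 | {[(1E,4R,6E)-8-bromo-1-iodoocta-1,6-dien-4-yl]oxy}(tert-butyl)dimethylsilane | BrC/C=C/C[C@@H](O[Si](C)(C)C(C)(C)C)C/C=C/I | intermediate
33 | (4R)-4-benzyl-3-propanoyl-1,3-oxazolidin-2-one | CCC(=O)N1[C@H](Cc2ccccc2)COC1=O | starting material
34 | (4R)-4-benzyl-3-[(2S,4E,7R,9E)-7-[(tert-butyldimethylsilyl)oxy]-10-iodo-2-methyldeca-4,9-dienoyl]-1,3-oxazolidin-2-one | I/C=C/C[C@H](O[Si](C)(C)C(C)(C)C)C/C=C/C[C@H](C)C(=O)N1[C@H](Cc2ccccc2)COC1=O | intermediate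
35 | (2S,4E,7R,9E)-7-[(tert-butyldimethylsilyl)oxy]-10-iodo-2-methyldeca-4,9-dien-1-ol | I/C=C/C[C@H](O[Si](C)(C)C(C)(C)C)C/C=C/C[C@H](C)CO | intermediate
36 | ethyl 2-oxo-3-(triphenyl-λ5-phosphanylidene)propanoate | CCOC(=O)C(=O)C=P(c1ccccc1)(c1ccccc1)c1ccccc1 | starting material
37 | (2S,4E,7R,9E)-7-[(tert-butyldimethylsilyl)oxy]-10-iodo-2-methyldeca-4,9-dienal | I/C=C/C[C@H](O[Si](C)(C)C(C)(C)C)C/C=C/C[C@H](C)C=O | intermediate
38 | ethyl (3E,5S,7E,10R,12E)-10-[(tert-butyldimethylsilyl)oxy]-13-iodo-5-methyl-2-oxotrideca-3,7,12-trienoate | I/C=C/C[C@H](O[Si](C)(C)C(C)(C)C)C/C=C/C[C@H](C)/C=C/C(=O)C(=O)OCC | intermediate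
39 | prop-2-enal | C=CC=O | starting material
40 | ethanethioic S-acid | CC(=O)S | starting material
41 | S-(3-oxopropyl) ethanethioate | CC(=O)SCCC=O | intermediate
42 | ethyl (4S,5S,7E,10R,12E)-4-[(2S)-1-(acetylsulfanyl)-3-oxopropan-2-yl]-10-[(tert-butyldimethylsilyl)oxy]-13-iodo-5-methyl-2-oxotrideca-7,12-dienoate | I/C=C/C[C@H](O[Si](C)(C)C(C)(C)C)C/C=C/C[C@H](C)[C@H](CC(=O)C(=O)OCC)[C@H](CSC(C)=O)C=O | intermediate
43 | 3-bromo derivative of 42 (bromine on the carbon next to the keto group, both epimers) | I/C=C/C[C@H](O[Si](C)(C)C(C)(C)C)C/C=C/C[C@H](C)[C@H](C(Br)C(=O)C(=O)OCC)[C@H](CSC(C)=O)C=O | intermediate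
44 | ethyl {(2S,3S,4R)-4-formyl-3-[(2S,4E,7R,9E)-7-[(tert-butyldimethylsilyl)oxy]-10-iododeca-4,9-dien-2-yl]thiolan-2-yl}(oxo)acetate (all-trans thiolane) | I/C=C/C[C@H](O[Si](C)(C)C(C)(C)C)C/C=C/C[C@H](C)[C@@H]1[C@@H](C(=O)C(=O)OCC)SC[C@H]1C=O | intermediate
45 | β-keto ester joining 22 and 44 (3-oxopropanoate on the tertiary oxygen, ketone on thiolane C4) | COC(=O)[C@]1(OC(=O)CC(=O)[C@@H]2CS[C@H](C(=O)C(=O)OCC)[C@H]2[C@@H](C)C/C=C/C[C@@H](O[Si](C)(C)C(C)(C)C)C/C=C/I)C[C@@H](C)C(C)=C[C@H]1C/C=C/[Sn](CCCC)(CCCC)CCCC | intermediate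
46 | 21-membered β-keto macrolactone with (E,E)-diene | COC(=O)[C@]12C[C@@H](C)C(C)=C[C@H]1C/C=C/C=C/C[C@H](O[Si](C)(C)C(C)(C)C)C/C=C/C[C@H](C)[C@@H]1[C@@H](C(=O)C(=O)OCC)SC[C@H]1C(=O)CC(=O)O2 | intermediate
47 | ethyl ester of the target | CC1=C[C@H]2C/C=C/C=C/C[C@H](O)C/C=C/C[C@H](C)[C@@H]3[C@@H](C(=O)C(=O)OCC)SC[C@H]3C(=O)C3=C(O)[C@@]2(C[C@H]1C)OC3=O | intermediate
48 | CNP0224658.3 | CC1=C[C@H]2C/C=C/C=C/C[C@H](O)C/C=C/C[C@H](C)[C@@H]3[C@@H](C(=O)C(=O)O)SC[C@H]3C(=O)C3=C(O)[C@@]2(C[C@H]1C)OC3=O | target

**Totals**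

Total step count: 31. Longest linear sequence: 17 steps (steps 1–6, 9–15, 28–31).

**Steps most likely to fail**

Step 9 (carries the new-method label). What may go wrong: loss of site selectivity in the doubly deprotonated species (the ylide carbon rather than the enolate carbon attacking the acetate, or a premature intermolecular Wittig reaction), and thermal fragmentation of the dioxolanone enolate before it is alkylated. The fallback sets out from 7 and comes back at 15; it separates the two bond formations and uses no phosphorus. Lactone 7 is opened with LiOH and fully silylated (t-BuMe2SiOTf, 2,6-lutidine) to the tris-silyl hydroxy acid derivative F1. Pivalaldehyde with Me3SiOTf (cat.) at −25 °C turns its α-silyloxy silyl ester into the cis-dioxolanone silyl ether F2. LiN(SiMe3)2 at −78 °C and 12 give the allylated ketone F3 (enolate allylation anti to tert-butyl, no second carbanion present). HF·pyridine frees the primary alcohol F4, and Dess–Martin oxidation gives the keto aldehyde F5. Intramolecular McMurry coupling (TiCl3, Zn–Cu, DME) then joins the aldehyde and ketone carbons to give 15.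

Step 10. What may go wrong: poor facial selectivity at the exocyclic methylene, or 1,4-addition and over-reduction across the conjugated diene. The fallback sets out from 15 and comes back at 18; it moves the hydrogenation to a rigid cis-fused bicycle. NaOMe in MeOH gives the diol F6. TEMPO/PhI(OAc)2 oxidises the primary alcohol through the lactol to the cis-fused γ-lactone F7. H2 with RhCl(PPh3)3 then adds from the convex face of the bicycle to give the methyl-bearing lactone F8. i-Bu2AlH at −78 °C reduces the lactone (more reactive than the hindered tertiary methyl ester) to lactol 18.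

Step 27. What may go wrong: unselective bromination (bromohydrin formation at the chain alkenes or bromination next to the aldehyde) and retro-Michael or elimination processes during the base-induced ring closure. The fallback sets out from 42 and comes back at 44; it forms the C–S bond from electrophilic sulfur instead of electrophilic carbon. Hydrazine acetate in DMF removes the S-acetyl group to give the thiol F9. N-Chlorosuccinimide at −78 °C converts it into the sulfenyl chloride F10, which should sulfenylate the enol of the α-keto ester intramolecularly (five-membered ring closure at sulfur). Et3N then equilibrates the two α-carbonyl centres to the all-trans thiolane 44.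

**Further compounds**

F1 | step 9 | tert-butyldimethylsilyl (2S,3R)-2-[(tert-butyldimethylsilyl)oxy]-3-{[(tert-butyldimethylsilyl)oxy]methyl}-5-[(2,2-dimethylpropanoyl)oxy]pentanoate | CC(C)(C)[Si](C)(C)OC[C@@H](CCOC(=O)C(C)(C)C)[C@H](O[Si](C)(C)C(C)(C)C)C(=O)O[Si](C)(C)C(C)(C)C
F2 | step 9 | cis-dioxolanone analogue of 9 with CH2OSi(t-Bu)Me2 in place of CH2PPh3+ | CC(C)(C)[C@H]1O[C@@H]([C@@H](CO[Si](C)(C)C(C)(C)C)CCOC(=O)C(C)(C)C)C(=O)O1
F3 | step 9 | C-allylated methyl ketone from F2 (new CH2 trans to tert-butyl) | CC(C)(C)[C@H]1O[C@@](CC(=C)C(C)=O)([C@@H](CO[Si](C)(C)C(C)(C)C)CCOC(=O)C(C)(C)C)C(=O)O1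
F4 | step 9 | primary alcohol from F3 | CC(C)(C)[C@H]1O[C@@](CC(=C)C(C)=O)([C@@H](CO)CCOC(=O)C(C)(C)C)C(=O)O1
F5 | step 9 | keto aldehyde from F4 | CC(C)(C)[C@H]1O[C@@](CC(=C)C(C)=O)([C@@H](C=O)CCOC(=O)C(C)(C)C)C(=O)O1
F6 | step 10 | methyl (1S,2R)-1-hydroxy-2-(2-hydroxyethyl)-4-methyl-5-methylidenecyclohex-3-ene-1-carboxylate | COC(=O)[C@]1(O)CC(=C)C(C)=C[C@H]1CCO
F7 | step 10 | cis-fused γ-lactone (methyl 5-methyl-6-methylidene-2-oxo-hexahydro-1-benzofuran-7a-carboxylate) | COC(=O)[C@]12CC(=C)C(C)=C[C@H]1CC(=O)O2
F8 | step 10 | cis-fused γ-lactone with ring CH(CH3) set (methyl cis to ring oxygen) | COC(=O)[C@]12C[C@@H](C)C(C)=C[C@H]1CC(=O)O2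
F9 | step 27 | thiol from S-deacetylation of 42 | I/C=C/C[C@H](O[Si](C)(C)C(C)(C)C)C/C=C/C[C@H](C)[C@H](CC(=O)C(=O)OCC)[C@H](CS)C=O
F10 | step 27 | sulfenyl chloride from F9 | I/C=C/C[C@H](O[Si](C)(C)C(C)(C)C)C/C=C/C[C@H](C)[C@H](CC(=O)C(=O)OCC)[C@H](CSCl)C=O
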